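3 questions stand on one flask, and we try to carry them on 1 number.

| flask | substrate | partner | remark | time |
|---|---|---|---|---|
| winter | 0.50 M | 1.5 M | the very flask that is asked about, followed so far |  |
| summer | 1 M | 1.5 M | run made earlier |  |
| flask | 0.50 M | 1.50 M |  | 15 min |

| run | time / min | mono adduct / % | bis adduct / % | substrate / % |
|---|---|---|---|---|
| winter | 1.50 | 27 | 2 | 73 |
| winter | 3.00 | 33 | 13 | 48 |
| winter | 5.00 | 34 | 27 | 33 |
| winter | 6.00 | 31 | 31 | 27 |
| summer | 2.50 | 25 | 6 | 54 |
| summer | 5.00 | 28 | 14 | 35 |
| summer | 8.00 | 27 | 28 | 20 |
| summer | 10.0 | 25 | 32 | 16 |

(readings scatter by 2 percentage points)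

* equivalents of partner to substrate, everything else as given, that leave most mono adduct at 15 min
* the amount of mono adduct then, in percent of the substrate charged
* the amount of mono adduct with the amounts as given

- the numbers in the tables scatter by 2 percentage points (one standard deviation)

Let s and m be substrate and mono adduct as fractions of the substrate charged. If partner turns substrate into mono adduct and mono adduct into bis adduct, both rates hold the same partner, so dividing one by the other removes partner and time: dm/ds = κm/s − 1, hence m = (s^κ − s)/(1 − κ). We read the selectivity factor κ, second rate constant over first, from the winter run as bis adduct gained divided by mean mono adduct times the logarithm of the fall in substrate: 0.933.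

In this two-step picture less partner moves a flask more slowly along the curve, not higher. The curve peaks at m = 38.1%, where s = 35.5%, and the last reading of the winter run lies past that, with s at 27%.

Was one number enough? At the readings taken at 5.00 min the curve stands 4 percentage points above the winter run but 10 points above the summer run, so no: the gap is wider in the summer run, whose substrate charge is 1 M against 0.50 M.

The forecast gives 17.5% (15% to 20.5%) as charged and 28.5% at best, at 1.35 equiv: “the optimum is flat near 1.35 equiv, about 28%”.

The flask as charged gives 16.3%, inside that range, and at best 25.4% at 1.52 equiv.

    substrate + mono adduct → side product (k = 0.170 M⁻¹ min⁻¹)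
    partner + mono adduct → bis adduct (k = 0.160 M⁻¹ min⁻¹)
    substrate + partner → mono adduct (k = 0.170 M⁻¹ min⁻¹)

At 15 min the flask makes mono adduct at 0.352 of the rate at which it is used up. With 5.6% of substrate left in this flask, κ gives 17.8% against 16.3%; for the same flask read at 4.0 min, with 38.4% of substrate left, it gives 38.0% against 33.0%.

The readings stem from a simulated flask with constants of no real substance.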